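A small charge of protic impurity, 0.0130 M, opens my ledger for the partner, the limiting reagent by charge against the racemate in this flask.

in all of them: left-handed substrate 0.13 M; right-handed substrate 0.13 M; free catalyst 2.2 mol%

|  | partner | protic impurity | remark |
|---|---|---|---|
| birch | 1.2 equiv | 0.0065 M | run made earlier |
| ash | 1.2 equiv | 0.026 M | run made earlier |
| cedar | 1.8 equiv | 0.013 M | run made earlier |
| flask | 1.20 equiv | 0.0130 M |  |

| run | time / h | left-handed product / % | left-handed substrate / % |
|---|---|---|---|
| birch | 1.00 | 10.4 | 38.8 |
| birch | 2.00 | 14.3 | 35.5 |
| birch | 3.00 | 17.4 | 32.9 |
| birch | 4.00 | 16.7 | 31.4 |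
| birch | 5.00 | 18.9 | 32.2 |
| birch | 6.00 | 19.2 | 31.9 |
| birch | 8.00 | 20.8 | 30.2 |
| ash | 0.500 | 7.6 | 42.9 |
| ash | 0.833 | 9.5 | 40.3 |
| ash | 1.33 | 9.8 | 39.0 |
| ash | 2.00 | 12.1 | 37.6 |
| ash | 3.00 | 13.6 | 36.2 |
| ash | 5.00 | 15.8 | 33.7 |
| ash | 8.00 | 18.2 | 34.5 |
| cedar | 0.667 | 11.9 | 36.1 |
| cedar | 2.00 | 19.6 | 31.0 |
| cedar | 3.00 | 22.7 | 26.3 |
| cedar | 5.00 | 24.9 | 27.0 |
| cedar | 8.00 | 25.2 | 24.8 |

(standard deviation of a reading: 1 percentage point)

- free catalyst is single-handed; left-handed substrate and right-handed substrate are mirror images of each other, charged as a racemate, each of them at the stated concentration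

- apparent order in partner when 10% of the left-handed substrate and right-handed substrate together are converted (percent change of the rate of making left-handed product for one percent more partner charged)

I assume that one partner goes per impurity and one per substrate turned. As fractions of the partner charge, the impurity takes 8.33% and the asked conversion of 10% takes 16.7%, so 75.0% stands free at that point. One percent more charge then gives 1.33 percent more free partner, and I call this ratio of charge to free partner the gearing.

The birch run adds 3.9 percentage points from 1.00 h to 2.00 h, 2.4 points from 2.00 h to 4.00 h and 4.1 points from 4.00 h to 8.00 h, steps per doubling of time that I take as of one size, given a scatter of 1 point on each reading. I read this as catalyst lost in pairs. On that reading, conversion follows free partner times the logarithm of the catalyst's fall, so my first answer, the gearing, goes back in: with more partner the same conversion is reached after less fall, and the order is the gearing times one plus that logarithm.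

The ash run stands near the point at its first two readings. Its mean rate up to 0.500 h is 2.66 times its rate from there to 0.833 h, a rough reading with wide scatter. I borrow that ratio from the ash run, with its 0.026 M of impurity, as a stand-in for the catalyst's fall in this flask, so my reckoning of the order is 2.64.

The forecast gives 1.4, lower than my figure, with the words “More partner seems to raise both rate and catalyst survival”.

The flask gives 2.7.

    partner + free catalyst + left-handed substrate → free catalyst + left-handed product (k = 31.0 /M²/min)
    partner + free catalyst + right-handed substrate → free catalyst + right-handed product (k = 6.20 /M²/min)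
    2 free catalyst → spent catalyst (k = 13.0 /M/min)
    partner + protic impurity → quenched reagent (k = 27.0 /M/min)

This flask's order is twice the gearing. The pairwise loss of free catalyst is the largest single effect on it: in the same flask without that step the order is 1.3, the size of the gearing. That loss adds 1.41 to the order.

Readings and results stem from a simulated flask for an exercise; noise was put on by code.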